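**Plan**

- Germacrane numbering is used (ring C1–C10, lactone C12, methylene C13, C14 on C10, C15 on C4). The retrosynthesis cuts, in this order, the C6 ester C–O bond, C11=C13, the ring bond C5–C6, C6–C7, the lactone (C7–C11 and O–C12), C9–C10 and C3–C4.
- Forward, the C14/C10–C5/C15 chain is made first, by carbomagnesiation of a silylpropargyl alcohol and hydrozirconation–iodination. Its alkenyl metal opens (S)-epichlorohydrin, the derived epoxide becomes a butenolide, and C6 is added as a dioxolanyl radical. The ten-membered ring then closes between C5 and C6, and methylenation and acylation finish the molecule.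
- The feature that allows the key step: C6 is an allylic carbinol carbon bonded to C5 of the in-ring C4=C5 alkene (C3 and C6 cis) and to C7 of the trans-fused γ-lactone (ring O–C8–C7–C11–C12). A C5 alkenyl metal and a C6 aldehyde carried by that lactone can therefore be joined.
- Stereochemistry: C8 comes from (S)-epichlorohydrin; C7 from radical addition anti to the C8 chain; C6 from the ring closure under control of C7, correctable by oxidation and reduction.
- Alkene geometry: C4=C5 from anti-carbomagnesiation and retentive iododesilylation; C1=C10 from syn hydrozirconation; the side-chain alkene from a stabilised Wittig reaction.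

Key step: step 12

Remark: C15 carries a tert-butyldiphenylsilyl (TBDPS) ether rather than a more labile silyl group so that it survives the aqueous acid of step 11; the α-selanyl lactone and the Mannich intermediates are C11 epimer mixtures, which does not matter because C11 becomes sp2.
Remark: the CIP descriptor at C7 switches between R and S with the substituent on O6 although the geometry never changes; the SMILES strings are authoritative.

Step 1
Reactants: 1 pent-3-yn-1-ol
Product: 2 5-bromopent-2-yne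
Conditions: CBr4, PPh3, CH2Cl2, 0 °C
Reagents that add atoms: carbon tetrabromide, BrC(Br)(Br)Br
Why: Appel bromination, in which the alcohol attacks the bromophosphonium ion and bromide displaces Ph3P=O by SN2 at the primary carbon, leaving the internal alkyne untouched.

Step 2
Reactants: 2 5-bromopent-2-yne; 3 3-(trimethylsilyl)prop-2-yn-1-ol
Product: 6 (E)-2-(pent-3-yn-1-yl)-3-(trimethylsilyl)prop-2-en-1-ol, via pent-3-yn-1-ylmagnesium bromide 4 (not isolated), via alkenylmagnesium alkoxide chelate 5 (not isolated)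
Conditions: Mg, Et2O, reflux; then 3 (0.4 equiv), CuI (10 mol%), Et2O, 0 °C → rt; H2O
Reagents that add atoms: none
Why: Copper-catalysed carbomagnesiation of a propargylic alcohol, in which the magnesium alkoxide of 3 directs the pentynyl group to C4 and magnesium to C5 within the five-membered chelate 5 (net anti addition), so that protonolysis leaves silicon cis to the new chain and trans to CH2OH, the geometry later needed at C4=C5.

Step 3
Reactants: 6 (E)-2-(pent-3-yn-1-yl)-3-(trimethylsilyl)prop-2-en-1-ol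
Product: 7 tert-butyl{[(E)-2-(pent-3-yn-1-yl)-3-(trimethylsilyl)prop-2-en-1-yl]oxy}diphenylsilane
Conditions: t-BuPh2SiCl, imidazole, DMF, rt
Reagents that add atoms: tert-butyl(chloro)diphenylsilane, CC(C)(C)[Si](Cl)(c1ccccc1)c1ccccc1
Why: Imidazole-promoted silylation of a primary allylic alcohol, giving an ether robust enough for the organolithium, photochemical and aqueous acid steps ahead.

Step 4
Reactants: 7 tert-butyl{[(E)-2-(pent-3-yn-1-yl)-3-(trimethylsilyl)prop-2-en-1-yl]oxy}diphenylsilane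
Product: 9 tert-butyl{[(E)-2-[(E)-4-iodopent-3-en-1-yl]-3-(trimethylsilyl)prop-2-en-1-yl]oxy}diphenylsilane, via alkenylzirconocene chloride 8 (not isolated)
Conditions: Cp2Zr(H)Cl (2 equiv), THF, 50 °C; then I2, THF, 0 °C
Reagents that add atoms: iodine, II
Why: Hydrozirconation–iodinolysis, in which Cp2Zr(H)Cl adds syn to the only alkyne, excess hydride at 50 °C lets zirconium settle on the less hindered methyl-bearing carbon C10, and I2 cleaves C–Zr with retention, so the later C9 substituent will be trans to C2.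

Step 5
Reactants: 9 tert-butyl{[(E)-2-[(E)-4-iodopent-3-en-1-yl]-3-(trimethylsilyl)prop-2-en-1-yl]oxy}diphenylsilane; 10 (S)-epichlorohydrin
Product: 13 (2S,4E,8E)-8-[(tert-butyldiphenylsilyloxy)methyl]-1-chloro-4-methyl-9-(trimethylsilyl)nona-4,8-dien-2-ol, via alkenyllithium 11 (not isolated), via alkenylmagnesium bromide 12 (not isolated)
Conditions: t-BuLi (2.0 equiv), Et2O, −78 °C; MgBr2·OEt2, −78 → −20 °C; CuI (10 mol%), 10, THF, −40 → 0 °C; H2O
Reagents that add atoms: none
Why: Iodine–lithium exchange with retention, transmetalation to magnesium and copper-catalysed SN2 opening of the epoxide at its unsubstituted carbon form C9–C10, while the C8 stereocentre is the one bought with (S)-epichlorohydrin and its C–O bond is never broken.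

Step 6
Reactants: 13 (2S,4E,8E)-8-[(tert-butyldiphenylsilyloxy)methyl]-1-chloro-4-methyl-9-(trimethylsilyl)nona-4,8-dien-2-ol
Product: 14 (2S)-2-[(2E,6E)-6-[(tert-butyldiphenylsilyloxy)methyl]-2-methyl-7-(trimethylsilyl)hepta-2,6-dien-1-yl]oxirane
Conditions: K2CO3, MeOH, rt
Reagents that add atoms: none
Why: Intramolecular Williamson etherification (3-exo-tet), in which the C8 alkoxide displaces the primary chloride, so C8 keeps its configuration and C7 becomes the new epoxide terminus.

Step 7
Reactants: 14 (2S)-2-[(2E,6E)-6-[(tert-butyldiphenylsilyloxy)methyl]-2-methyl-7-(trimethylsilyl)hepta-2,6-dien-1-yl]oxirane; 15 (phenylselanyl)acetic acid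
Product: 18 (5S)-5-[(2E,6E)-6-[(tert-butyldiphenylsilyloxy)methyl]-2-methyl-7-(trimethylsilyl)hepta-2,6-dien-1-yl]-3-(phenylselanyl)oxolan-2-one (both C3 epimers), via dilithium (phenylselanyl)acetate dianion 16 (not isolated), via γ-hydroxy acid 17 (not isolated)
Conditions: 15, LiN(i-Pr)2 (2.1 equiv per acid), THF, −78 → 0 °C; 14, 0 °C → rt; aq. HCl work-up; TsOH·H2O (cat.), benzene, rt
Reagents that add atoms: none
Why: Epoxide opening by a carboxylic acid dianion followed by acid-catalysed lactonisation, in which the α-carbon of 16 attacks the terminal epoxide carbon C7 by SN2 to form C7–C11 and the γ-hydroxy acid 17 closes to the γ-lactone without touching C8.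

Step 8
Reactants: 18 (5S)-5-[(2E,6E)-6-[(tert-butyldiphenylsilyloxy)methyl]-2-methyl-7-(trimethylsilyl)hepta-2,6-dien-1-yl]-3-(phenylselanyl)oxolan-2-one
Product: 20 (5S)-5-[(2E,6E)-6-[(tert-butyldiphenylsilyloxy)methyl]-2-methyl-7-(trimethylsilyl)hepta-2,6-dien-1-yl]furan-2(5H)-one, via selenoxide 19 (not isolated)
Conditions: NaIO4, NaHCO3, THF/MeOH/H2O, 0 °C → rt
Reagents that add atoms: none
Why: Selenoxide syn-elimination, in which periodate oxidises selenium and the selenoxide 19 eliminates toward the only β-hydrogens (on C7) to give the conjugated butenolide, the buffered medium being too weakly basic to enolise C8.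

Step 9
Reactants: 20 (5S)-5-[(2E,6E)-6-[(tert-butyldiphenylsilyloxy)methyl]-2-methyl-7-(trimethylsilyl)hepta-2,6-dien-1-yl]furan-2(5H)-one; 21 1,3-dioxolane
Product: 22 (4R,5S)-4-(1,3-dioxolan-2-yl)-5-[(2E,6E)-6-[(tert-butyldiphenylsilyloxy)methyl]-2-methyl-7-(trimethylsilyl)hepta-2,6-dien-1-yl]oxolan-2-one
Conditions: 21 (solvent), benzophenone (20 mol%), hν (350 nm, Pyrex), Ar, rt
Reagents that add atoms: none
Why: Photosensitised radical hydroalkylation (Giese-type addition), in which triplet benzophenone abstracts the acetal hydrogen of 21 and the nucleophilic dioxolan-2-yl radical adds to the electron-poor β-carbon C7 on the face opposite the C8 side chain, so C7 is set trans by C8.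

Step 10
Reactants: 22 (4R,5S)-4-(1,3-dioxolan-2-yl)-5-[(2E,6E)-6-[(tert-butyldiphenylsilyloxy)methyl]-2-methyl-7-(trimethylsilyl)hepta-2,6-dien-1-yl]oxolan-2-one
Product: 23 (4R,5S)-4-(1,3-dioxolan-2-yl)-5-[(2E,6E)-6-[(tert-butyldiphenylsilyloxy)methyl]-7-iodo-2-methylhepta-2,6-dien-1-yl]oxolan-2-one
Conditions: N-iodosuccinimide, 2,6-lutidine (0.5 equiv), (CF3)2CHOH, 0 °C; aq. work-up
Reagents that add atoms: N-iodosuccinimide, O=C1CCC(=O)N1I
Why: Electrophilic ipso-iododesilylation, in which iodonium attacks C5 and the β-silyl cation loses silicon before it can rotate, giving the vinyl iodide with retention (iodine cis to C3); it is placed after the photochemical step, which a vinyl iodide would not survive, and before the sensitive aldehyde is unmasked.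

Step 11
Reactants: 23 (4R,5S)-4-(1,3-dioxolan-2-yl)-5-[(2E,6E)-6-[(tert-butyldiphenylsilyloxy)methyl]-7-iodo-2-methylhepta-2,6-dien-1-yl]oxolan-2-one
Product: 24 (2S,3R)-2-[(2E,6E)-6-[(tert-butyldiphenylsilyloxy)methyl]-7-iodo-2-methylhepta-2,6-dien-1-yl]-5-oxooxolane-3-carbaldehyde
Conditions: 1 M aq. HCl, THF, rt
Reagents that add atoms: water, O
Why: Acid-catalysed acetal hydrolysis in a water-rich medium where water captures the oxocarbenium ion; the trans arrangement at C7 is the more stable one, and the TBDPS ether and vinyl iodide tolerate dilute aqueous acid.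

Step 12
Reactants: 24 (2S,3R)-2-[(2E,6E)-6-[(tert-butyldiphenylsilyloxy)methyl]-7-iodo-2-methylhepta-2,6-dien-1-yl]-5-oxooxolane-3-carbaldehyde
Product: 26 (6R,7S,8S)-15-(tert-butyldiphenylsilyloxy)-6-hydroxy-13-norgermacra-1(10)E,4E-dien-12,8-olide (C3 and C6 cis on C4=C5, trans lactone), via alkenylchromium dichloride 25 (not isolated)
Conditions: CrCl2 (10 equiv), NiCl2 (1 mol% of the CrCl2), degassed DMSO, rt, 24 added slowly to a final 0.002 M; aq. work-up
Reagents that add atoms: none
Why: Zerovalent nickel, formed from NiCl2 by divalent chromium, inserts into the C5–I bond with retention, the alkenylnickel transmetalates to trivalent chromium, and the alkenylchromium 25 adds 1,2 to the C6 aldehyde; this is the Nozaki–Hiyama–Kishi reaction in its known macrocyclising form for vinyl iodide aldehydes. The ten-membered carbocycle closes through the new C5–C6 bond by attack of C5 on the exocyclic carbonyl carbon (10-exo-trig), helped by the cis placement of C3 and the metal on C4=C5 and by the trans lactone, which carries both chain ends on adjacent carbons. The new stereocentre C6 is under substrate control by C7: a Felkin–Anh arrangement with C5 approaching anti to the C7–C8 bond (a ring torsion near 180°, normal in cyclodecadienes) and the carbonyl oxygen between C8 and C11 leads to 6R, whereas the gauche alternative would lead to 6S, so the configuration has to be verified at this stage. The step also needs addition to the aldehyde rather than the lactone carbonyl, secured by the aldehyde preference and low basicity of alkenylchromium reagents, and ring closure rather than oligomerisation, secured by slow addition at high dilution.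

Step 13
Reactants: 26 (6R,7S,8S)-15-(tert-butyldiphenylsilyloxy)-6-hydroxy-13-norgermacra-1(10)E,4E-dien-12,8-olide
Product: 27 (6R,7R,8S)-15-(tert-butyldiphenylsilyloxy)-6-(triethylsilyloxy)-13-norgermacra-1(10)E,4E-dien-12,8-olide
Conditions: Et3SiOTf, 2,6-lutidine, CH2Cl2, −78 °C
Reagents that add atoms: triethylsilyl trifluoromethanesulfonate, CC[Si](CC)(CC)OS(=O)(=O)C(F)(F)F
Why: Silylation of a hindered secondary alcohol with a silyl triflate and a non-nucleophilic base; the C6 hydroxyl is capped because as an alkoxide in the next step it could attack C12 and translactonise to the 6,12-olide.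

Step 14
Reactants: 27 (6R,7R,8S)-15-(tert-butyldiphenylsilyloxy)-6-(triethylsilyloxy)-13-norgermacra-1(10)E,4E-dien-12,8-olide
Product: 30 (6R,7R,8S)-15-(tert-butyldiphenylsilyloxy)-6-(triethylsilyloxy)germacra-1(10)E,4E,11(13)-trien-12,8-olide, via Mannich base 28 (not isolated), via trimethylammonium iodide 29 (not isolated)
Conditions: LiN(i-Pr)2, THF, −78 °C; CH2=NMe2+ I−, −78 °C → rt; MeI, MeOH, rt; NaHCO3 (aq.), CH2Cl2, rt
Reagents that add atoms: Eschenmoser's salt (N,N-dimethylmethyleneiminium iodide), C=[N+](C)C.[I-]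
Why: Lactone α-methylenation by the Mannich route, in which deprotonation at C11 (the only acidic C–H position) and aminomethylation are followed by N-methylation and mild-base E1cB loss of trimethylamine to give the exocyclic C11=C13 alkene.

Step 15
Reactants: 30 (6R,7R,8S)-15-(tert-butyldiphenylsilyloxy)-6-(triethylsilyloxy)germacra-1(10)E,4E,11(13)-trien-12,8-olide
Product: 31 (6R,7S,8S)-15-(tert-butyldiphenylsilyloxy)-6-hydroxygermacra-1(10)E,4E,11(13)-trien-12,8-olide
Conditions: pyridinium p-toluenesulfonate (cat.), MeOH/CH2Cl2, 0 °C → rt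
Reagents that add atoms: none
Why: Acid-catalysed methanolysis of the more labile triethylsilyl ether, to which the TBDPS ether at C15 and the methylene lactone are stable.

Step 16
Reactants: 32 (tert-butyldimethylsilyloxy)acetaldehyde; 33 ethyl 2-(triphenylphosphoranylidene)propanoate
Product: 34 ethyl (E)-4-(tert-butyldimethylsilyloxy)-2-methylbut-2-enoate
Conditions: CH2Cl2, rt
Reagents that add atoms: none
Why: Wittig olefination with a stabilised, α-branched ylide, which gives the (E)-trisubstituted enoate.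

Step 17
Reactants: 34 ethyl (E)-4-(tert-butyldimethylsilyloxy)-2-methylbut-2-enoate
Product: 35 (E)-4-(tert-butyldimethylsilyloxy)-2-methylbut-2-enoic acid
Conditions: LiOH, THF/MeOH/H2O, 0 °C → rt; 1 M HCl to pH 4, 0 °C
Reagents that add atoms: lithium hydroxide, [Li+].[OH-]
Why: Ester saponification, which the primary silyl ether tolerates together with a cold, brief acidification.

Step 18
Reactants: 31 (6R,7S,8S)-15-(tert-butyldiphenylsilyloxy)-6-hydroxygermacra-1(10)E,4E,11(13)-trien-12,8-olide; 35 (E)-4-(tert-butyldimethylsilyloxy)-2-methylbut-2-enoic acid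
Product: 37 (6R,7R,8S)-6-[(E)-4-(tert-butyldimethylsilyloxy)-2-methylbut-2-enoyloxy]-15-(tert-butyldiphenylsilyloxy)germacra-1(10)E,4E,11(13)-trien-12,8-olide, via mixed anhydride 36 (not isolated)
Conditions: 35, 2,4,6-trichlorobenzoyl chloride, Et3N, toluene, rt; then 31, 4-(dimethylamino)pyridine, toluene, rt
Reagents that add atoms: none
Why: Yamaguchi esterification, in which the mixed anhydride 36 passes the enoyl group through an acylpyridinium ion to the hindered allylic C6 hydroxyl with retention at C6.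

Step 19
Reactants: 37 (6R,7R,8S)-6-[(E)-4-(tert-butyldimethylsilyloxy)-2-methylbut-2-enoyloxy]-15-(tert-butyldiphenylsilyloxy)germacra-1(10)E,4E,11(13)-trien-12,8-olide
Product: 38 (6R,7R,8S)-15-hydroxy-6-[(E)-4-hydroxy-2-methylbut-2-enoyloxy]germacra-1(10)E,4E,11(13)-trien-12,8-olide (CNP0344932.2)
Conditions: HF·pyridine, pyridine, THF, 0 °C → rt
Reagents that add atoms: none
Why: Fluoride-mediated cleavage of both primary silyl ethers under buffered, non-basic conditions that spare the ester, the conjugated lactone and the allylic C6–O bond.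

**Compound list**

1 | pent-3-yn-1-ol | CC#CCCO | starting material
2 | 5-bromopent-2-yne | CC#CCCBr | intermediate
3 | 3-(trimethylsilyl)prop-2-yn-1-ol | C[Si](C)(C)C#CCO | starting material
4 | pent-3-yn-1-ylmagnesium bromide | CC#CCC[Mg]Br | intermediate (not isolated)
5 | alkenylmagnesium alkoxide chelate (Mg on C5, cis to CH2O) | CC#CCCC1=C([Si](C)(C)C)[Mg]OC1 | intermediate (not isolated)
6 | (E)-2-(pent-3-yn-1-yl)-3-(trimethylsilyl)prop-2-en-1-ol | CC#CCC/C(CO)=C\[Si](C)(C)C | intermediate
7 | tert-butyl{[(E)-2-(pent-3-yn-1-yl)-3-(trimethylsilyl)prop-2-en-1-yl]oxy}diphenylsilane | CC#CCC/C(CO[Si](c1ccccc1)(c1ccccc1)C(C)(C)C)=C\[Si](C)(C)C | intermediate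
8 | alkenylzirconocene chloride (Cp2Zr(Cl) on C10, cis to H1) | C/C(=C\CC/C(CO[Si](c1ccccc1)(c1ccccc1)C(C)(C)C)=C\[Si](C)(C)C)[Zr](Cl)(C1C=CC=C1)C1C=CC=C1 | intermediate (not isolated)
9 | tert-butyl{[(E)-2-[(E)-4-iodopent-3-en-1-yl]-3-(trimethylsilyl)prop-2-en-1-yl]oxy}diphenylsilane | C/C(I)=C\CC/C(CO[Si](c1ccccc1)(c1ccccc1)C(C)(C)C)=C\[Si](C)(C)C | intermediate
10 | (S)-epichlorohydrin | ClC[C@@H]1CO1 | starting material
11 | alkenyllithium from 9 (Li in place of I) | C/C([Li])=C\CC/C(CO[Si](c1ccccc1)(c1ccccc1)C(C)(C)C)=C\[Si](C)(C)C | intermediate (not isolated)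
12 | alkenylmagnesium bromide from 11 | C/C([Mg]Br)=C\CC/C(CO[Si](c1ccccc1)(c1ccccc1)C(C)(C)C)=C\[Si](C)(C)C | intermediate (not isolated)
13 | (2S,4E,8E)-8-[(tert-butyldiphenylsilyloxy)methyl]-1-chloro-4-methyl-9-(trimethylsilyl)nona-4,8-dien-2-ol | ClC[C@@H](O)C/C(C)=C/CC/C(CO[Si](c1ccccc1)(c1ccccc1)C(C)(C)C)=C\[Si](C)(C)C | intermediate
14 | (2S)-2-[(2E,6E)-6-[(tert-butyldiphenylsilyloxy)methyl]-2-methyl-7-(trimethylsilyl)hepta-2,6-dien-1-yl]oxirane | C1O[C@H]1C/C(C)=C/CC/C(CO[Si](c2ccccc2)(c2ccccc2)C(C)(C)C)=C\[Si](C)(C)C | intermediate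
15 | (phenylselanyl)acetic acid | OC(=O)C[Se]c1ccccc1 | starting material
16 | dilithium (phenylselanyl)acetate dianion | [Li+].[Li+].[O-]C(=O)[CH-][Se]c1ccccc1 | intermediate (not isolated)
17 | (4S,6E,10E)-10-[(tert-butyldiphenylsilyloxy)methyl]-4-hydroxy-6-methyl-2-(phenylselanyl)-11-(trimethylsilyl)undeca-6,10-dienoic acid | OC(=O)C([Se]c1ccccc1)C[C@@H](O)C/C(C)=C/CC/C(CO[Si](c1ccccc1)(c1ccccc1)C(C)(C)C)=C\[Si](C)(C)C | intermediate (not isolated)
18 | (5S)-5-[(2E,6E)-6-[(tert-butyldiphenylsilyloxy)methyl]-2-methyl-7-(trimethylsilyl)hepta-2,6-dien-1-yl]-3-(phenylselanyl)oxolan-2-one (C3 epimers) | O=C1O[C@@H](C/C(C)=C/CC/C(CO[Si](c2ccccc2)(c2ccccc2)C(C)(C)C)=C\[Si](C)(C)C)CC1[Se]c1ccccc1 | intermediate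
19 | selenoxide of 18 | O=C1O[C@@H](C/C(C)=C/CC/C(CO[Si](c2ccccc2)(c2ccccc2)C(C)(C)C)=C\[Si](C)(C)C)CC1[Se](=O)c1ccccc1 | intermediate (not isolated)
20 | (5S)-5-[(2E,6E)-6-[(tert-butyldiphenylsilyloxy)methyl]-2-methyl-7-(trimethylsilyl)hepta-2,6-dien-1-yl]furan-2(5H)-one | O=C1O[C@@H](C/C(C)=C/CC/C(CO[Si](c2ccccc2)(c2ccccc2)C(C)(C)C)=C\[Si](C)(C)C)C=C1 | intermediate
21 | 1,3-dioxolane | C1COCO1 | starting material
22 | (4R,5S)-4-(1,3-dioxolan-2-yl)-5-[(2E,6E)-6-[(tert-butyldiphenylsilyloxy)methyl]-2-methyl-7-(trimethylsilyl)hepta-2,6-dien-1-yl]oxolan-2-one | O1CCOC1[C@@H]1CC(=O)O[C@H]1C/C(C)=C/CC/C(CO[Si](c2ccccc2)(c2ccccc2)C(C)(C)C)=C\[Si](C)(C)C | intermediate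
23 | (4R,5S)-4-(1,3-dioxolan-2-yl)-5-[(2E,6E)-6-[(tert-butyldiphenylsilyloxy)methyl]-7-iodo-2-methylhepta-2,6-dien-1-yl]oxolan-2-one | O1CCOC1[C@@H]1CC(=O)O[C@H]1C/C(C)=C/CC/C(CO[Si](c2ccccc2)(c2ccccc2)C(C)(C)C)=C\I | intermediate
24 | (2S,3R)-2-[(2E,6E)-6-[(tert-butyldiphenylsilyloxy)methyl]-7-iodo-2-methylhepta-2,6-dien-1-yl]-5-oxooxolane-3-carbaldehyde | O=C[C@@H]1CC(=O)O[C@H]1C/C(C)=C/CC/C(CO[Si](c2ccccc2)(c2ccccc2)C(C)(C)C)=C\I | intermediate (key-step precursor)
25 | alkenylchromium dichloride from 24 (CrCl2 in place of I) | O=C[C@@H]1CC(=O)O[C@H]1C/C(C)=C/CC/C(CO[Si](c2ccccc2)(c2ccccc2)C(C)(C)C)=C\[Cr](Cl)Cl | intermediate (not isolated)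
26 | (6R,7S,8S)-15-(tert-butyldiphenylsilyloxy)-6-hydroxy-13-norgermacra-1(10)E,4E-dien-12,8-olide | C1C(=O)O[C@H]2C/C(C)=C/CC/C(CO[Si](c3ccccc3)(c3ccccc3)C(C)(C)C)=C\[C@@H](O)[C@H]12 | intermediate (key-step product)
27 | (6R,7R,8S)-15-(tert-butyldiphenylsilyloxy)-6-(triethylsilyloxy)-13-norgermacra-1(10)E,4E-dien-12,8-olide | C1C(=O)O[C@H]2C/C(C)=C/CC/C(CO[Si](c3ccccc3)(c3ccccc3)C(C)(C)C)=C\[C@@H](O[Si](CC)(CC)CC)[C@H]12 | intermediate
28 | 13-(dimethylamino)-11,13-dihydro derivative of 30 (Mannich base, C11 epimers) | CN(C)CC1C(=O)O[C@H]2C/C(C)=C/CC/C(CO[Si](c3ccccc3)(c3ccccc3)C(C)(C)C)=C\[C@@H](O[Si](CC)(CC)CC)[C@H]12 | intermediate (not isolated)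
29 | trimethylammonium iodide of 28 | C[N+](C)(C)CC1C(=O)O[C@H]2C/C(C)=C/CC/C(CO[Si](c3ccccc3)(c3ccccc3)C(C)(C)C)=C\[C@@H](O[Si](CC)(CC)CC)[C@H]12.[I-] | intermediate (not isolated)
30 | (6R,7R,8S)-15-(tert-butyldiphenylsilyloxy)-6-(triethylsilyloxy)germacra-1(10)E,4E,11(13)-trien-12,8-olide | C=C1C(=O)O[C@H]2C/C(C)=C/CC/C(CO[Si](c3ccccc3)(c3ccccc3)C(C)(C)C)=C\[C@@H](O[Si](CC)(CC)CC)[C@H]12 | intermediate
31 | (6R,7S,8S)-15-(tert-butyldiphenylsilyloxy)-6-hydroxygermacra-1(10)E,4E,11(13)-trien-12,8-olide | C=C1C(=O)O[C@H]2C/C(C)=C/CC/C(CO[Si](c3ccccc3)(c3ccccc3)C(C)(C)C)=C\[C@@H](O)[C@H]12 | intermediate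
32 | (tert-butyldimethylsilyloxy)acetaldehyde | O=CCO[Si](C)(C)C(C)(C)C | starting material
33 | ethyl 2-(triphenylphosphoranylidene)propanoate | CCOC(=O)C(C)=P(c1ccccc1)(c1ccccc1)c1ccccc1 | starting material
34 | ethyl (E)-4-(tert-butyldimethylsilyloxy)-2-methylbut-2-enoate | CCOC(=O)/C(C)=C/CO[Si](C)(C)C(C)(C)C | intermediate
35 | (E)-4-(tert-butyldimethylsilyloxy)-2-methylbut-2-enoic acid | OC(=O)/C(C)=C/CO[Si](C)(C)C(C)(C)C | intermediate
36 | mixed anhydride of 35 with 2,4,6-trichlorobenzoic acid | O=C(OC(=O)/C(C)=C/CO[Si](C)(C)C(C)(C)C)c1c(Cl)cc(Cl)cc1Cl | intermediate (not isolated)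
37 | (6R,7R,8S)-6-[(E)-4-(tert-butyldimethylsilyloxy)-2-methylbut-2-enoyloxy]-15-(tert-butyldiphenylsilyloxy)germacra-1(10)E,4E,11(13)-trien-12,8-olide | C=C1C(=O)O[C@H]2C/C(C)=C/CC/C(CO[Si](c3ccccc3)(c3ccccc3)C(C)(C)C)=C\[C@@H](OC(=O)/C(C)=C/CO[Si](C)(C)C(C)(C)C)[C@H]12 | intermediate
38 | (6R,7R,8S)-15-hydroxy-6-[(E)-4-hydroxy-2-methylbut-2-enoyloxy]germacra-1(10)E,4E,11(13)-trien-12,8-olide (CNP0344932.2) | C=C1C(=O)O[C@H]2C/C(C)=C/CC/C(CO)=C\[C@@H](OC(=O)/C(C)=C/CO)[C@H]12 | target

**Step count**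

Total: 19 steps. Longest linear sequence: 17 steps (steps 1–15, 18 and 19, from pent-3-yn-1-ol); steps 16 and 17 make the side-chain acid.

**Steps most likely to fail**

Step 12. The alkenylchromium may add to the wrong face of the C6 aldehyde. Fallback: setting out from 24, the ring is still closed between C5 and C6 as in step 12, but the C6 configuration is no longer asked of that reaction. The (6S)-epimeric allylic alcohol F1, alone or mixed with 26, is oxidised with Dess–Martin periodinane and NaHCO3 to the macrocyclic C6 enone F2. The ketone is then reduced under reagent control by Corey–Bakshi–Shibata reduction with BH3·SMe2 and the oxazaborolidine enantiomer chosen by the usual model ((R)-2-methyl-CBS-oxazaborolidine if the C5 alkenyl branch acts as the larger group). This comes back to the route at 26.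

Step 9. Photoexcited benzophenone may engage the two trisubstituted alkenes (oxetane formation, scrambling of alkene geometry) instead of abstracting hydrogen from the dioxolane, and the anti selectivity may erode. Fallback: setting out from 20, C6 is added by an ionic conjugate addition. (Isopropoxydimethylsilyl)methylmagnesium chloride with CuBr·SMe2 and Me3SiCl in THF at −78 °C adds anti to the C8 chain and gives the trans 4-[(isopropoxydimethylsilyl)methyl] lactone F3. Iododesilylation of the vinylsilane (N-iodosuccinimide, hexafluoroisopropanol, 0 °C) is done while C6 is still masked, so that no free hydroxyl can intercept an iodonium ion at C1=C10, and gives the vinyl iodide F4. Tamao–Fleming oxidation (H2O2, KF, KHCO3, THF/MeOH) then gives the trans 4-(hydroxymethyl) lactone F5, and Dess–Martin oxidation returns to the route at 24.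

Step 11. The oxocarbenium ion formed on acetal opening may be captured by the C1=C10 alkene in a cationic cyclisation, or forcing conditions may cause β-elimination of the lactone oxygen or epimerisation at C7. Fallback: setting out from 20, C6 is brought in at the alcohol oxidation level so that no acidic unmasking is needed. Benzophenone-sensitised photoaddition of methanol gives the trans 4-(hydroxymethyl) lactone F6, and Dess–Martin oxidation with NaHCO3 gives the aldehyde F7, which still carries the vinylsilane. Iododesilylation (N-iodosuccinimide, 2,6-lutidine, hexafluoroisopropanol, 0 °C) comes back to the route at 24.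

**Further compounds**

F1 | step 12 | (6S,7S,8S)-15-(tert-butyldiphenylsilyloxy)-6-hydroxy-13-norgermacra-1(10)E,4E-dien-12,8-olide (C6 epimer of 26) | C1C(=O)O[C@H]2C/C(C)=C/CC/C(CO[Si](c3ccccc3)(c3ccccc3)C(C)(C)C)=C\[C@H](O)[C@H]12
F2 | step 12 | (7R,8S)-15-(tert-butyldiphenylsilyloxy)-6-oxo-13-norgermacra-1(10)E,4E-dien-12,8-olide | C1C(=O)O[C@H]2C/C(C)=C/CC/C(CO[Si](c3ccccc3)(c3ccccc3)C(C)(C)C)=C\C(=O)[C@H]12
F3 | step 9 | (4R,5S)-5-[(2E,6E)-6-[(tert-butyldiphenylsilyloxy)methyl]-2-methyl-7-(trimethylsilyl)hepta-2,6-dien-1-yl]-4-[(isopropoxydimethylsilyl)methyl]oxolan-2-one | CC(C)O[Si](C)(C)C[C@@H]1CC(=O)O[C@H]1C/C(C)=C/CC/C(CO[Si](c2ccccc2)(c2ccccc2)C(C)(C)C)=C\[Si](C)(C)C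
F4 | step 9 | (4R,5S)-5-[(2E,6E)-6-[(tert-butyldiphenylsilyloxy)methyl]-7-iodo-2-methylhepta-2,6-dien-1-yl]-4-[(isopropoxydimethylsilyl)methyl]oxolan-2-one | CC(C)O[Si](C)(C)C[C@@H]1CC(=O)O[C@H]1C/C(C)=C/CC/C(CO[Si](c2ccccc2)(c2ccccc2)C(C)(C)C)=C\I
F5 | step 9 | (4S,5S)-5-[(2E,6E)-6-[(tert-butyldiphenylsilyloxy)methyl]-7-iodo-2-methylhepta-2,6-dien-1-yl]-4-(hydroxymethyl)oxolan-2-one (trans) | OC[C@@H]1CC(=O)O[C@H]1C/C(C)=C/CC/C(CO[Si](c2ccccc2)(c2ccccc2)C(C)(C)C)=C\I
F6 | step 11 | (4S,5S)-5-[(2E,6E)-6-[(tert-butyldiphenylsilyloxy)methyl]-2-methyl-7-(trimethylsilyl)hepta-2,6-dien-1-yl]-4-(hydroxymethyl)oxolan-2-one (trans) | OC[C@@H]1CC(=O)O[C@H]1C/C(C)=C/CC/C(CO[Si](c2ccccc2)(c2ccccc2)C(C)(C)C)=C\[Si](C)(C)C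
F7 | step 11 | (2S,3R)-2-[(2E,6E)-6-[(tert-butyldiphenylsilyloxy)methyl]-2-methyl-7-(trimethylsilyl)hepta-2,6-dien-1-yl]-5-oxooxolane-3-carbaldehyde | O=C[C@@H]1CC(=O)O[C@H]1C/C(C)=C/CC/C(CO[Si](c2ccccc2)(c2ccccc2)C(C)(C)C)=C\[Si](C)(C)C
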